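## The problem

4-O-Demethylplanaic acid (25) is a depside. Two 2-methoxy-6-pentylbenzoyl units are joined by an aryl ester between the carboxyl carbon of ring A (the ring with the free 4-hydroxyl) and O4 of ring B (the ring with the free carboxylic acid). The molecule has no stereocentre, so every difficulty is one of regiochemistry and chemoselectivity. In each ring the oxygens on C2 and C4 are meta to each other and must end up different: a methyl ether on C2, a hydroxyl or acyloxy group on C4. In a preformed 2,4-dihydroxybenzoate the unchelated 4-hydroxyl reacts first, so the 2-methyl ether cannot be reached by direct alkylation without protection. The inter-ring ester joins a phenol to a benzoic acid with both ortho positions occupied, so it forms slowly. Once formed it is the bond most easily broken by hydroxide, alkoxide or fluoride, and anything removed after the coupling must leave under neutral conditions. The electron-rich benzoic acids can decarboxylate in hot acid, and the carboxyl of ring B must be masked during the coupling. The feature that opens a short route is that each ring is a 1,2,4,6-tetrasubstituted benzene in which C2 can be the carbonyl carbon of a vinylketene and C4 the oxygen-bearing carbon of an ynol ether. C1 and C6, with carboxyl and pentyl, are then the alkene carbons of a β-pentyl enoate, so the two oxygens arrive as different groups by construction and one ring synthesis serves both halves.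

## Retrosynthesis

**25 to 24.** The last step should be neutral. The two O–CH2Ph bonds of dibenzyl compound 24 are therefore cut last: the benzyl ether on O4 of ring A and the benzyl ester of ring B. A methyl ester on ring B would need nucleophilic dealkylation next to the depside ester, and a silyl ether on ring A would need fluoride. Hydrogenolysis removes both benzyl groups in one operation and touches neither the aryl ester nor the methyl ethers. Compound 24 is no simpler in skeleton, but the forward step only has to be a clean hydrogenolysis.

**24 to 20 and 22.** The C(=O)–O bond between the rings is the convergent cut. It gives acid 20 and phenol 22, which share one carbon skeleton and differ only at O4 and at the carboxyl. Building ring A onto ring B instead would require two different ring syntheses. The forward reaction must acylate a phenol with an acid whose carbonyl lies between a pentyl and a methoxy group. Activation as mixed trifluoroacetic anhydride 23 is chosen because it reacts through an acylium-type species that is indifferent to ortho substituents.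

**22, 21, 20, 19 back to 18.** Both halves are traced to one compound. Phenol 22 comes from hydroxy acid 21 by benzylation of the carboxylate only, and 21 from acid 20 by cleavage of its benzyl ether, so part of 20 is diverted to ring B. Acid 20 comes from methyl ester 19 (ester O–CH3 bond) and 19 from phenol 18 (ether O–CH3 bond on C2). In 18 the two ring oxygens are already distinct, O2 free and O4 benzylated, so the methylation needs no selectivity. The only demanding step is the cleavage of the doubly shielded ester of 19, which must occur at the methyl group and not at the carbonyl.

**18 to 13 and 6.** Four arene bonds are cut: C1–C2, C2–C3, C4–C5 and C5–C6. C2 with its oxygen becomes a ketene carbonyl carbon, C1 and C6 the alkene of an enoate, C5 the diazo carbon of diazo ketone 13, and C3–C4 the triple bond of ynol ether 6. Compared with functionalising a preformed resorcinol ring, this cut sets the substitution pattern and the O2/O4 distinction together. The precursors are much simpler: an acyclic eleven-carbon diazo ketone with one alkene of defined geometry, and a two-carbon alkyne. The forward reaction must generate vinylketene 14 without disturbing the E alkene, and the (2+2) addition must follow the polarity of both partners.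

**13 back to 7 and 8.** Removing the diazo group gives methyl ketone 11; the forward diazo transfer needs prior trifluoroacetylation because a simple ketone methyl group is not acidic enough. The ester O–CH3 bond leads to acid 10. The C2=C3 double bond of 10 is cut as an aldol condensation between C3 of octan-2-one (7) and the aldehyde carbon of glyoxylic acid (8). An olefination of a 2,3-diketone would have to distinguish two similar carbonyls, whereas the aldol uses the inherent difference between the methylene and methyl sides of 7 under acid catalysis. The forward aldol must choose C3 over C1 and give the E alkene.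

**6 back to 1 and 2.** Ynol ether 6 is traced to dichlorovinyl ether 4, and 4 at its O–C(vinyl) bond to benzyl alcohol (1) and trichloroethylene (2), which serves as a source of dichloroacetylene (3). O-Alkylation of an ynolate is not an alternative because it goes on carbon. The forward steps are two dehydrochlorinations, and the product must be kept cold.

## Roads not taken

**Alternative 1:** The cut removes the C6–pentyl and C1–carboxyl bonds of one ring at once and leads to 1-fluoro-3-methoxy-5-(triisopropylsilyloxy)benzene A1. Forward, A1 is lithiated between fluorine and methoxyl and loses fluoride to give aryne A2. Pentylmagnesium bromide A3 adds at the aryne carbon remote from the methoxyl, and the magnesiated carbon next to the methoxyl is carboxylated to give acid A4.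

- Merits: two C–C bonds form in one flask on an existing ring, the acid is obtained directly, and the oxygens are already differentiated in A1. It is clearly shorter, about three steps to a ring A acid against eight to acid 20, and it needs no hindered ester cleavage (step 8 of the chosen route).
- Weak points: three ring positions of A1 compete for lithiation. Lithiation between fluorine and the silyloxy group gives the other aryne and, after the same sequence, an isomer with the two oxygens interchanged; the bulky silyl group disfavours this but does not exclude it. The Grignard reagent must also beat the alkyllithium base to the aryne. The silyl ether would have to be removed from the depside with fluoride, which endangers the aryl ester, or be exchanged for benzyl at extra cost.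
- Comparison: the chosen plan is longer. It sets against this a regiochemistry fixed by bond polarity rather than by kinetic competition between ring positions, and an O4 benzyl group that leaves with the benzyl ester in one neutral step.

**Alternative 2:** The depside C–O bond and the arene bond C1–C6 of ring A are both made in the key step, from ring B phenol 22 and diketo-dioxinone A5. Heating A5 releases acylketene A6 by cycloreversion. Phenol 22 captures it on oxygen to give aryl trioxododecanoate A7, and aldol condensation of C2 onto the C7 ketone with dehydration gives depside A8.

- Merits: the hindered aryl ester is formed without activating a di-ortho-substituted benzoic acid, because ring A does not yet exist when the C–O bond forms. In this respect it is better than step 11 of the chosen route.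
- Weak points: A8 carries ring A as a 2,4-dihydroxybenzoate, so the O2/O4 problem is left unsolved and must be handled on the base-sensitive depside. That means 4-O-protection, methylation of the chelated 2-hydroxyl under base, and deprotection. Phenol 22 must still be made by another ring synthesis, and the polycarbonyl chain of A5 and A7 can close in other ways.
- Comparison: the chosen plan answers the ester-bond problem with acylium-type activation, for which hindered depside acids are the usual case, and solves the oxygen differentiation at the ring-forming step.

**Alternative 3:** The cut goes through arene bonds C3–C4 and C5–C6. C4 and C5 come from ketene dibenzyl acetal A10 and the other four ring carbons from pyranone A9. Forward, the nucleophilic CH2 carbon of A10 bonds to C6 of A9 and the acetal carbon to C3. Bridged lactone A11 then loses its lactone bridge by cycloreversion and one benzyloxy group by elimination, giving A12, which is identical with compound 19.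

- Merits: it arrives one step further than the chosen key step, since O2 already carries its methyl group. It is thermal and needs no diazo compound or photochemical equipment. On paper it reaches 19 in about five steps in the longest line against seven, so it is shorter.
- Weak points: the 4-methoxy group deactivates the pyranone for a cycloaddition with an electron-rich alkene. The reacting terminus C6 carries the pentyl group, so the first bond must form at a fully substituted carbon. The forcing temperatures this implies are those at which the acid-sensitive, non-commercial acetal A10 decomposes or adds in conjugate fashion. The regiochemistry depends on the C5 ester outweighing the C4 donor.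
- Comparison: the chosen plan sets against the shorter count that all its ring bonds form between unhindered, electronically matched carbons at room temperature, with direct precedent for resorcinol monoethers. The cost is one easy methylation (step 7).

Key step: step 6

Assumption: positions are numbered as in the benzoates (C1 carries the carboxyl carbon), ring A is the acyl ring with the free 4-hydroxyl and ring B the ring with the free carboxyl; glyoxylic acid 8 is used as its commercial monohydrate.

## Route

Step 1
Reactants: 1 benzyl alcohol, 2 trichloroethylene
Product: 4 benzyl (E)-1,2-dichlorovinyl ether, via dichloroacetylene 3 (not isolated)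
Conditions: KH, THF, 0 °C to rt; then Cl2C=CHCl, −50 °C to rt
Reagents that add atoms: none
Why: KH forms the alkoxide and dehydrochlorinates 2 to dichloroacetylene 3; anti addition of the alkoxide to 3 and protonation should give the (E)-dichlorovinyl ether (net vinylic substitution by elimination–addition), the standard entry to alkoxyacetylenes.

Step 2
Reactants: 4 benzyl (E)-1,2-dichlorovinyl ether
Product: 6 benzyl ethynyl ether, via lithium acetylide 5 (not isolated)
Conditions: n-BuLi (2.3 equiv), Et2O, −78 to −40 °C; then H2O, −40 to 0 °C
Reagents that add atoms: none
Why: n-BuLi removes HCl from 4 and exchanges the remaining chlorine for lithium to give acetylide 5, which is protonated cold (double dehydrohalogenation to an alkynyl ether). The product is kept cold and used at once because benzyl alkynyl ethers rearrange sigmatropically on warming.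

Step 3
Reactants: 7 octan-2-one, 8 glyoxylic acid
Product: 10 (E)-3-acetyloct-2-enoic acid, via aldol adduct 9 (not isolated)
Conditions: 85% H3PO4, excess 7, 80 °C
Reagents that add atoms: none
Why: Acid-catalysed crossed aldol condensation: the more substituted enol of 7 (C3) adds to the aldehyde carbon of 8, which has no α-hydrogen and cannot self-condense. Dehydration of adduct 9 should give the conjugated acid with acetyl trans to carboxyl, the open-chain thermodynamic isomer.

Step 4
Reactants: 10 (E)-3-acetyloct-2-enoic acid
Product: 11 methyl (E)-3-acetyloct-2-enoate
Conditions: MeI, KHCO3, DMF, rt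
Reagents that add atoms: iodomethane, CI
Why: SN2 O-alkylation of the potassium carboxylate; hydrogen carbonate is too weak to enolise the ketone or move the double bond. Diazomethane is avoided because it would add as a 1,3-dipole to the electron-poor alkene.

Step 5
Reactants: 11 methyl (E)-3-acetyloct-2-enoate
Product: 13 methyl (E)-3-(2-diazoacetyl)oct-2-enoate, via trifluoroacetyl diketone 12 (not isolated)
Conditions: LiN(SiMe3)2, THF, −78 °C (11 added to the base); CF3CO2CH2CF3, −78 °C; dilute HCl work-up; then MsN3, Et3N, H2O, MeCN, rt
Reagents that add atoms: methanesulfonyl azide, CS(=O)(=O)N=[N+]=[N-]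
Why: Detrifluoroacetylative diazo transfer: the kinetic lithium enolate of the methyl ketone (its only enolisable α-position) undergoes Claisen acylation to diketone 12, whose activated methylene accepts the diazo group from MsN3, and the trifluoroacetyl group leaves on the sulfonamide nitrogen. Adding the ketone to the base keeps free enone away from the enolate, and the alkene geometry is not touched.

Step 6
Reactants: 13 methyl (E)-3-(2-diazoacetyl)oct-2-enoate, 6 benzyl ethynyl ether
Product: 18 methyl 4-(benzyloxy)-2-hydroxy-6-pentylbenzoate, via vinylketene 14 (not isolated), via vinylcyclobutenone 15 (not isolated), via dienylketene 16 (not isolated), via cyclohexadienone 17 (not isolated)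
Conditions: 13 (1.2 equiv), 6 (1.0 equiv), hν (254 nm, low-pressure Hg lamps, Vycor), degassed ClCH2CH2Cl, rt; then 80 °C
Reagents that add atoms: none
Why: This is the Danheiser benzannulation in its photochemical diazo ketone form: irradiation expels N2 from 13 and the alkenyl group shifts to the diazo carbon (Wolff rearrangement, arene bond C5–C6) to give vinylketene 14. The ketene C=C adds the triple bond of 6 in a (2+2) cycloaddition, the ketene carbonyl carbon bonding to the nucleophilic terminal CH of the ynol ether (C2–C3) and the ketene α-carbon to the oxygen-bearing carbon (C4–C5); this polarity match fixes the meta relation of the two oxygens. Cyclobutenone 15 opens reversibly by 4π conrotatory electrocyclic cleavage to dienylketene 16, and the rotamer with the alkenyl group turned inward closes the six-membered carbocycle by thermal 6π disrotatory electrocyclisation (C1–C2) to dienone 17, which tautomerises to phenol 18. No stereocentre is formed, and those of 15 and 17 vanish on aromatisation. The E geometry of 13 places the ester on the outside of the closing triene and away from the ketene, so closure on carbon is unhindered and cyclisation of the ketene onto the ester carbonyl oxygen, open to a Z isomer, is geometrically excluded. The ketene oxygen becomes the free, hydrogen-bonded 2-hydroxyl and the ynol ether oxygen arrives as the benzyl ether on C4. Ynol ether 6 is the limiting component and heating begins only after the irradiation stage, because 6 does not survive warming.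

Step 7
Reactants: 18 methyl 4-(benzyloxy)-2-hydroxy-6-pentylbenzoate
Product: 19 methyl 4-(benzyloxy)-2-methoxy-6-pentylbenzoate
Conditions: MeI, K2CO3, DMF, 45 °C
Reagents that add atoms: iodomethane, CI
Why: Williamson methylation of the only free hydroxyl; its hydrogen bond to the ester slows the reaction, hence DMF and gentle warming. No selectivity is needed because O4 is already benzylated.

Step 8
Reactants: 19 methyl 4-(benzyloxy)-2-methoxy-6-pentylbenzoate
Product: 20 4-(benzyloxy)-2-methoxy-6-pentylbenzoic acid
Conditions: LiI (anhydrous), pyridine, reflux; then cold 1 M HCl
Reagents that add atoms: none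
Why: Iodide attacks the ester methyl group (SN2 dealkylation with alkyl–oxygen cleavage), so the carbonyl shielded by two ortho substituents need not be reached; pyridine traps the iodomethane. Aryl methyl and benzyl ethers are much poorer electrophiles, and the acid is liberated cold to avoid decarboxylation.

Step 9
Reactants: 20 4-(benzyloxy)-2-methoxy-6-pentylbenzoic acid
Product: 21 4-hydroxy-2-methoxy-6-pentylbenzoic acid
Conditions: H2 (1 atm), Pd/C, EtOAc, rt
Reagents that add atoms: none
Why: Catalytic hydrogenolysis of the aryl benzyl ether; the carboxylic acid, the methyl ether and the ring are inert under these conditions.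

Step 10
Reactants: 21 4-hydroxy-2-methoxy-6-pentylbenzoic acid
Product: 22 benzyl 4-hydroxy-2-methoxy-6-pentylbenzoate
Conditions: BnBr (1.05 equiv), KHCO3, DMF, rt
Reagents that add atoms: benzyl bromide, BrCc1ccccc1
Why: Hydrogen carbonate ionises the carboxylic acid but not the phenol, so benzyl bromide alkylates the carboxylate oxygen chemoselectively (SN2 esterification). Alkylation at the carboxylate oxygen is not hindered by the ortho groups.

Step 11
Reactants: 20 4-(benzyloxy)-2-methoxy-6-pentylbenzoic acid, 22 benzyl 4-hydroxy-2-methoxy-6-pentylbenzoate
Product: 24 benzyl 4-{[4-(benzyloxy)-2-methoxy-6-pentylbenzoyl]oxy}-2-methoxy-6-pentylbenzoate, via mixed anhydride 23 (not isolated)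
Conditions: (CF3CO)2O, toluene, rt
Reagents that add atoms: none
Why: Depside esterification through mixed anhydride 23: with two ortho substituents it ionises readily towards a linear acylium-type species that is indifferent to steric shielding, and the phenol oxygen of 22 is acylated. The ring of 22 is deactivated towards C-acylation by its ester, and the benzyl groups should tolerate the trifluoroacetic acid formed at room temperature.

Step 12
Reactants: 24 benzyl 4-{[4-(benzyloxy)-2-methoxy-6-pentylbenzoyl]oxy}-2-methoxy-6-pentylbenzoate
Product: 25 4-[(4-hydroxy-2-methoxy-6-pentylbenzoyl)oxy]-2-methoxy-6-pentylbenzoic acid (4-O-demethylplanaic acid)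
Conditions: H2 (1 atm), Pd/C, EtOAc, rt
Reagents that add atoms: none
Why: Hydrogenolysis cleaves both benzylic C–O bonds (ether on ring A, ester on ring B) under neutral conditions. The aryl ester between the rings has no benzylic C–O bond and should survive, as do the methyl ethers.

## Compound list

1 | benzyl alcohol | OCc1ccccc1 | starting material
2 | trichloroethylene | ClC=C(Cl)Cl | starting material
3 | dichloroacetylene | ClC#CCl | intermediate
4 | benzyl (E)-1,2-dichlorovinyl ether | Cl/C=C(/Cl)OCc1ccccc1 | intermediate
5 | lithium (benzyloxy)ethynide | [Li]C#COCc1ccccc1 | intermediate
6 | benzyl ethynyl ether | C#COCc1ccccc1 | intermediate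
7 | octan-2-one | CCCCCCC(C)=O | starting material
8 | glyoxylic acid | O=CC(=O)O | starting material
9 | 3-acetyl-2-hydroxyoctanoic acid (racemic, mixture of diastereomers) | CCCCCC(C(C)=O)C(O)C(=O)O | intermediate
10 | (E)-3-acetyloct-2-enoic acid | CC(=O)/C(CCCCC)=C/C(=O)O | intermediate
11 | methyl (E)-3-acetyloct-2-enoate | CC(=O)/C(CCCCC)=C/C(=O)OC | intermediate
12 | methyl (E)-3-(4,4,4-trifluoro-3-oxobutanoyl)oct-2-enoate | O=C(CC(=O)/C(CCCCC)=C/C(=O)OC)C(F)(F)F | intermediate
13 | methyl (E)-3-(2-diazoacetyl)oct-2-enoate | [N-]=[N+]=CC(=O)/C(CCCCC)=C/C(=O)OC | intermediate
14 | methyl (2E)-5-oxo-3-pentylpenta-2,4-dienoate | O=C=C/C(CCCCC)=C/C(=O)OC | intermediate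
15 | methyl (E)-3-[2-(benzyloxy)-4-oxocyclobut-2-en-1-yl]oct-2-enoate (racemic) | CCCCC/C(=C\C(=O)OC)C1C(OCc2ccccc2)=CC1=O | intermediate
16 | methyl (2E,4E)-5-(benzyloxy)-7-oxo-3-pentylhepta-2,4,6-trienoate | O=C=C/C(OCc1ccccc1)=C\C(CCCCC)=C\C(=O)OC | intermediate
17 | methyl 4-(benzyloxy)-2-oxo-6-pentylcyclohexa-3,5-diene-1-carboxylate (racemic) | CCCCCC1=CC(OCc2ccccc2)=CC(=O)C1C(=O)OC | intermediate
18 | methyl 4-(benzyloxy)-2-hydroxy-6-pentylbenzoate | CCCCCc1cc(OCc2ccccc2)cc(O)c1C(=O)OC | intermediate
19 | methyl 4-(benzyloxy)-2-methoxy-6-pentylbenzoate | CCCCCc1cc(OCc2ccccc2)cc(OC)c1C(=O)OC | intermediate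
20 | 4-(benzyloxy)-2-methoxy-6-pentylbenzoic acid | CCCCCc1cc(OCc2ccccc2)cc(OC)c1C(=O)O | intermediate
21 | 4-hydroxy-2-methoxy-6-pentylbenzoic acid | CCCCCc1cc(O)cc(OC)c1C(=O)O | intermediate
22 | benzyl 4-hydroxy-2-methoxy-6-pentylbenzoate | CCCCCc1cc(O)cc(OC)c1C(=O)OCc1ccccc1 | intermediate
23 | 4-(benzyloxy)-2-methoxy-6-pentylbenzoic trifluoroacetic anhydride | CCCCCc1cc(OCc2ccccc2)cc(OC)c1C(=O)OC(=O)C(F)(F)F | intermediate
24 | benzyl 4-{[4-(benzyloxy)-2-methoxy-6-pentylbenzoyl]oxy}-2-methoxy-6-pentylbenzoate | CCCCCc1cc(OC(=O)c2c(CCCCC)cc(OCc3ccccc3)cc2OC)cc(OC)c1C(=O)OCc1ccccc1 | intermediate
25 | 4-[(4-hydroxy-2-methoxy-6-pentylbenzoyl)oxy]-2-methoxy-6-pentylbenzoic acid (4-O-demethylplanaic acid) | CCCCCc1cc(OC(=O)c2c(CCCCC)cc(O)cc2OC)cc(OC)c1C(=O)O | target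

## Step count and least certain steps

Total step count: 12. Longest linear sequence: 10 steps (steps 3 to 12, from 7 and 8 to 25). Ynol ether 6 is made in a two-step side branch (steps 1 and 2).

**Step 6 (key step).** Two processes are most likely to interfere. The first is E-to-Z photoisomerisation of the enoate at 254 nm, after which the ketene can cyclise onto the ester carbonyl oxygen instead of adding the ynol ether. The second is thermal rearrangement of the benzyl ynol ether before all the ketene is captured, which lowers the conversion and leaves ketene to acylate the product phenol. The fallback sets out from 13 and returns at 18. Diazo ketone 13 is irradiated in the same way with commercial ethoxyacetylene (C#COCC), which withstands 80 °C and can be used in excess so that ketene capture outruns isomerisation. This should give methyl 4-ethoxy-2-hydroxy-6-pentylbenzoate F1. BBr3 in CH2Cl2 (−78 to 0 °C) removes the ethyl group to give methyl 2,4-dihydroxy-6-pentylbenzoate F2. BnBr (1 equiv) with K2CO3 in acetone then benzylates the unchelated 4-hydroxyl selectively to give 18. The benzyl group is thus introduced after ring formation instead of being carried through the photochemical step.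

**Step 3.** The aldol addition may occur at the methyl group (C1) of 7 instead of C3, and the Z acid may close to its cyclic lactol form; either gives mixtures that are hard to separate at the acid stage. The fallback sets out from 7 and returns at 11. Ketone 7 is converted into its more substituted silyl enol ether, (Z)-trimethyl(oct-2-en-2-yloxy)silane F3 (Me3SiCl, NaI, Et3N, MeCN). Mukaiyama aldol addition to methyl glyoxylate (TiCl4, CH2Cl2, −78 °C) gives methyl 3-acetyl-2-hydroxyoctanoate F4 as a diastereomer mixture. Mesylation (MsCl, Et3N, CH2Cl2, 0 °C) gives methyl 3-acetyl-2-(methylsulfonyloxy)octanoate F5, which is not isolated and eliminates under the same conditions to 11. The regiochemistry is then fixed by the enol ether and the ester is obtained directly.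

**Step 5.** The lithium enolate may add in conjugate fashion to the doubly activated alkene of another molecule, or the base may deprotonate the allylic CH2 of the pentyl group; both consume material before trifluoroacetylation. The fallback sets out from 11 and returns at 13. Ketone 11 is heated with N,N-dimethylformamide dimethyl acetal (toluene, 80 °C) to give the enaminone methyl (2E)-3-[(2E)-3-(dimethylamino)prop-2-enoyl]oct-2-enoate F6. Diazo transfer from TsN3 (MeCN, rt) to its electron-rich C=C bond, with loss of the formamidine fragment, gives 13 without any enolate being formed.

**Step 8.** Dealkylation may be incomplete at temperatures the molecule tolerates, the C2 methyl ether may also be cleaved (iodide attack assisted by lithium chelation), and the electron-rich acid may decarboxylate on acidification. The fallback sets out from 19 and returns at 20. Ester 19 is reduced with LiAlH4 (THF, 0 °C) to [4-(benzyloxy)-2-methoxy-6-pentylphenyl]methanol F7. Oxidation with MnO2 (CH2Cl2, rt) gives 4-(benzyloxy)-2-methoxy-6-pentylbenzaldehyde F8, and Pinnick oxidation (NaClO2, NaH2PO4, 2-methylbut-2-ene, t-BuOH/H2O) gives 20. No reagent has to attack the shielded carbonyl as a nucleophile other than hydride.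

**Step 11.** O-Acylation of the deactivated phenol may be slow, so that ring acylation by the acylium species or acid-induced loss of the benzyl ether competes. The fallback sets out from 20 and returns at 24. Acid 20 is converted with oxalyl chloride and catalytic DMF (CH2Cl2, 0 °C) into 4-(benzyloxy)-2-methoxy-6-pentylbenzoyl chloride F9. This is added to the sodium phenoxide of 22 (NaH, THF, 0 °C to rt) to give 24 under basic instead of acidic conditions.

## Further compounds

F1 | step 6 | methyl 4-ethoxy-2-hydroxy-6-pentylbenzoate | CCCCCc1cc(OCC)cc(O)c1C(=O)OC
F2 | step 6 | methyl 2,4-dihydroxy-6-pentylbenzoate | CCCCCc1cc(O)cc(O)c1C(=O)OC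
F3 | step 3 | (Z)-trimethyl(oct-2-en-2-yloxy)silane | C/C(O[Si](C)(C)C)=C/CCCCC
F4 | step 3 | methyl 3-acetyl-2-hydroxyoctanoate | CCCCCC(C(C)=O)C(O)C(=O)OC
F5 | step 3 | methyl 3-acetyl-2-(methylsulfonyloxy)octanoate | CCCCCC(C(C)=O)C(OS(C)(=O)=O)C(=O)OC
F6 | step 5 | methyl (2E)-3-[(2E)-3-(dimethylamino)prop-2-enoyl]oct-2-enoate | CN(C)/C=C/C(=O)/C(CCCCC)=C/C(=O)OC
F7 | step 8 | [4-(benzyloxy)-2-methoxy-6-pentylphenyl]methanol | CCCCCc1cc(OCc2ccccc2)cc(OC)c1CO
F8 | step 8 | 4-(benzyloxy)-2-methoxy-6-pentylbenzaldehyde | CCCCCc1cc(OCc2ccccc2)cc(OC)c1C=O
F9 | step 11 | 4-(benzyloxy)-2-methoxy-6-pentylbenzoyl chloride | CCCCCc1cc(OCc2ccccc2)cc(OC)c1C(=O)Cl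
A1 | alternative 1 | 1-fluoro-3-methoxy-5-(triisopropylsilyloxy)benzene | COc1cc(F)cc(O[Si](C(C)C)(C(C)C)C(C)C)c1
A2 | alternative 1 | 3-methoxy-5-(triisopropylsilyloxy)benzyne | COC1=CC(O[Si](C(C)C)(C(C)C)C(C)C)=CC#C1
A3 | alternative 1 | pentylmagnesium bromide | CCCCC[Mg]Br
A4 | alternative 1 | 2-methoxy-6-pentyl-4-(triisopropylsilyloxy)benzoic acid | CCCCCc1cc(O[Si](C(C)C)(C(C)C)C(C)C)cc(OC)c1C(=O)O
A5 | alternative 2 | 2,2-dimethyl-6-(2,4-dioxononyl)-4H-1,3-dioxin-4-one | CCCCCC(=O)CC(=O)CC1=CC(=O)OC(C)(C)O1
A6 | alternative 2 | dodec-1-ene-1,3,5,7-tetrone | CCCCCC(=O)CC(=O)CC(=O)C=C=O
A7 | alternative 2 | benzyl 2-methoxy-6-pentyl-4-[(3,5,7-trioxododecanoyl)oxy]benzoate | CCCCCC(=O)CC(=O)CC(=O)CC(=O)Oc1cc(OC)c(C(=O)OCc2ccccc2)c(CCCCC)c1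
A8 | alternative 2 | benzyl 4-[(2,4-dihydroxy-6-pentylbenzoyl)oxy]-2-methoxy-6-pentylbenzoate | CCCCCc1cc(OC(=O)c2c(CCCCC)cc(O)cc2O)cc(OC)c1C(=O)OCc1ccccc1
A9 | alternative 3 | methyl 4-methoxy-2-oxo-6-pentyl-2H-pyran-5-carboxylate | CCCCCc1oc(=O)cc(OC)c1C(=O)OC
A10 | alternative 3 | 1,1-bis(benzyloxy)ethene | C=C(OCc1ccccc1)OCc1ccccc1
A11 | alternative 3 | methyl 8,8-bis(benzyloxy)-5-methoxy-3-oxo-1-pentyl-2-oxabicyclo[2.2.2]oct-5-ene-6-carboxylate (racemic) | CCCCCC12CC(OCc3ccccc3)(OCc3ccccc3)C(C(OC)=C1C(=O)OC)C(=O)O2
A12 | alternative 3 | methyl 4-(benzyloxy)-2-methoxy-6-pentylbenzoate | CCCCCc1cc(OCc2ccccc2)cc(OC)c1C(=O)OC
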